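I began from a ratio, that of two first-order times, one from a run low in reagent and one from a run high in it. Closed, stirred flasks turned starting material and reagent into product under free catalyst, and the new flasks differed from one another in [reagent].

in all of them: starting material 0.10 M; free catalyst 50 µM
- ash: reagent 0.23 M; run made earlier
- maple: reagent 0.51 M; run made earlier
- oak: reagent 1.4 M; run made earlier
- Monday's: reagent 0.200 M; time 30 h
- Thursday's: reagent 0.400 M; time 30 h
- Tuesday's: reagent 0.800 M; time 30 h
- Wednesday's: reagent 1.50 M; time 30 h

| ash: time / h | ash: product / % | maple: time / h | maple: product / % | oak: time / h | oak: product / % |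
|---|---|---|---|---|---|
| 1.33 | 0.4 | 3.00 | 3.1 | 1.33 | 2.2 |
| 2.50 | 2.5 | 6.00 | 7.8 | 4.00 | 5.7 |
| 4.00 | 5.7 | 10.0 | 12.7 | 8.00 | 11.7 |
| 8.00 | 9.6 | 12.0 | 16.3 | 10.0 | 14.8 |
| 15.0 | 16.2 | 15.0 | 20.8 | 15.0 | 22.1 |

(scatter of a reading: 1 percentage point)

- a reading or a percentage of product counts all its forms, free or not
- "hardly changes" means that all values lie within two and a half points (for a concentration: within two and a half percent of the largest)

- amount of product at the end, in percent of the starting material charged for Monday's, Thursday's, Tuesday's, Wednesday's, in this order
- the shape of the row from first to last (falls all the way / rises all the way / rises, then falls / hardly changes / falls, then rises)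

From the last reading of a run I took the first-order time of the starting material (pseudo-first-order, with [reagent] held at its charge): the time of the reading divided by the natural logarithm of charged over left. I chose the two ends of the range, ash at the lowest charge and oak at the highest. Ash gave 84.9 h and oak 60.1 h, so ash ran slower, with a ratio of 0.708.

If the pace follows [reagent]/([reagent] + K), that ratio gives K = 0.124 M. This is the half-saturation concentration, the [reagent] at which the first-order time stands at twice its limit. It is a reading and carries the scatter of 1 percentage point on each of the two points. Oak then put the limiting time at 55.2 h. The maple run, which I had not used, served as a test: I reckoned 19.6% at 15.0 h against the reading of 20.8%. For the new flasks I reckoned 28.5%, 34.0%, 37.6% and 39.5%, in the order asked.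

The forecast gave 26%, 34%, 39% and 42%, a row that rises all the way: “The row rises throughout, flattening at the top.” It stood below my reckoning for Monday's flask and above it for Wednesday's.

The flasks gave 32.1%, 36.4%, 38.9% and 40.1%, a row that rises all the way, and Monday's flask stood above both estimates.

    free catalyst + product ⇌ idle complex, settled at all times (K = 13.0 M⁻¹)
    reagent + free catalyst ⇌ catalyst intermediate A (K = 5.80 M⁻¹, k = 58.0 M⁻¹ min⁻¹)
    crystals ⇌ product, rate k3*(cs3 - [product]) while solid is left; crystals form when [product] > cs3 (solubility = 4.90 mM, k = 0.0320 min⁻¹)
    catalyst intermediate D ⇌ free catalyst + product (K = 0.0730 M, k = 210 min⁻¹)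
    catalyst intermediate C → catalyst intermediate D (k = 1.90 min⁻¹)
    catalyst intermediate A ⇌ catalyst intermediate B (K = 1.80, k = 12.0 min⁻¹)
    starting material + catalyst intermediate B ⇌ catalyst intermediate C (K = 7.30 M⁻¹, k = 240 M⁻¹ min⁻¹)
    product + catalyst intermediate B → spent catalyst (k = 0.00340 M⁻¹ min⁻¹)

In Monday's flask at 13.7 h, catalyst intermediate C fell back 17 times faster than it went on. Measured against my half-saturation concentration, [reagent] stood at 1.36 times that value in Monday's flask at 30.0 h, with 24.8% of the catalyst charged free, and at 11.8 times that value in Wednesday's flask at 30.0 h, with 3.82% free.

The readings were computed on assumed constants, noise included.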